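The dihydropyran ring is cut across C4–C4a and O1–C2, which divides the target into 2,5-dimethylhydroquinone (C4a, C8a, O1) and all-E geranylgeranial (C4, C3, C2 and the whole side chain). A chiral Brønsted acid should join them in one operation: the ring carbon ortho to a phenol oxygen adds to the aldehyde carbon, water is lost, and the oxygen closes onto the methyl-bearing carbon inside a chiral ion pair, which sets the C2 quaternary stereocenter and gives a 2H-chromene. The step exploits the adjacent C–H and O–H of the symmetric hydroquinone as a 1,3-dinucleophile for the 1,3-dielectrophilic enal. Selective saturation of C3=C4 completes the synthesis.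

Key step: step 2

Assumption: the sense of induction of the chiral acid at a methyl/alkyl-substituted allyl terminus cannot be read safely from a model; both antipodes of the acid are equally accessible, and the one that furnishes the (2R) product in a test run would be used.

Step 1
Reactants: 1 all-E geranylgeraniol
Product: 2 all-E geranylgeranial
Conditions: activated MnO2 (excess), CH2Cl2, rt
Reagents that add atoms: none
Why: Activated MnO2 oxidises allylic alcohols selectively to enals under neutral heterogeneous conditions and stops at the aldehyde, so the 2E geometry and the isolated alkenes should be preserved (allylic alcohol oxidation).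

Step 2
Reactants: 2 all-E geranylgeranial (limiting); 3 2,5-dimethylhydroquinone (3 equiv)
Product: 6 (R)-3,4-dehydro-β-tocotrienol, via benzylic allylic carbinol 4 (not isolated), via vinylogous ortho-quinone methide 5 (not isolated)
Conditions: 3,3'-bis(2,4,6-triisopropylphenyl)-5,5',6,6',7,7',8,8'-octahydro-1,1'-binaphthalene-2,2'-diyl N-triflylphosphoramide, (ArO)2P(O)NHSO2CF3 (10 mol%, enantiomer chosen for the configuration of 6), 5 Å MS, toluene/CH2Cl2 (2:1), slow addition of 2, −40 → 0 °C, Ar
Reagents that add atoms: none
Why: Proposed new method: the chiral acid activates the enal carbonyl, the hydroquinone carbon ortho to OH adds 1,2 (Friedel–Crafts hydroxyalkylation, the β-carbon being shielded by full substitution) to give carbinol 4, and acid-promoted loss of water from this benzylic and allylic alcohol gives the O-protonated form of oxatriene 5 as a contact ion pair, held by hydrogen bonds between the phenol OH and the phosphoramide anion. The closest known reactions are the racemic chromenylation of phenols by enals (condensation, then oxa-6π electrocyclization) and the chiral N-triflylphosphoramide-catalysed asymmetric allylic etherification of 2-(3-hydroxyalk-1-enyl)phenols to 2,2-disubstituted 2H-chromenes, which passes through the same cation. The pyran ring closes by 6-endo attack of the phenol oxygen on the tertiary allyl terminus, equivalent to a disrotatory oxa-6π electrocyclization of 5 inside the catalyst pocket. The C2 stereocenter is set in this closure by the chiral anion, which must tell the methyl group from the homofarnesyl chain on a terminus whose E geometry is inherited from 2. The chemoselectivity needed is ionisation of the carbinol in preference to protonation of the three isolated trisubstituted alkenes, which the low temperature and the much greater stability of the aryl-conjugated allyl cation should secure. A second annulation is held back by the excess of 3, and no regioisomer can form because both free ring positions of 3 are equivalent.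

Step 3
Reactants: 6 (R)-3,4-dehydro-β-tocotrienol
Product: 7 (R)-β-tocotrienol
Conditions: H2 (1 atm), RhCl(PPh3)3 (5 mol%), degassed benzene/EtOH (1:1), rt
Reagents that add atoms: none
Why: Homogeneous hydrogenation with RhCl(PPh3)3 discriminates strongly by alkene substitution, so the cis-disubstituted, aryl-conjugated C3=C4 bond should be saturated while the three trisubstituted side-chain alkenes stay untouched, and no bond to C2 is broken, so the stereocenter is carried through unchanged.

Compound list
1 | (2E,6E,10E)-3,7,11,15-tetramethylhexadeca-2,6,10,14-tetraen-1-ol (all-E geranylgeraniol) | CC(C)=CCC/C(C)=C/CC/C(C)=C/CC/C(C)=C/CO | starting material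
2 | (2E,6E,10E)-3,7,11,15-tetramethylhexadeca-2,6,10,14-tetraenal (all-E geranylgeranial) | CC(C)=CCC/C(C)=C/CC/C(C)=C/CC/C(C)=C/C=O | intermediate
3 | 2,5-dimethylbenzene-1,4-diol (2,5-dimethylhydroquinone) | Cc1cc(O)c(C)cc1O | starting material
4 | 2-[(2E,6E,10E)-1-hydroxy-3,7,11,15-tetramethylhexadeca-2,6,10,14-tetraen-1-yl]-3,6-dimethylbenzene-1,4-diol (carbinol carbon of either configuration) | CC(C)=CCC/C(C)=C/CC/C(C)=C/CC/C(C)=C/C(O)c1c(C)c(O)cc(C)c1O | intermediate
5 | (6Z)-4-hydroxy-2,5-dimethyl-6-[(2E,6E,10E)-3,7,11,15-tetramethylhexadeca-2,6,10,14-tetraen-1-ylidene]cyclohexa-2,4-dien-1-one (neutral form of the ion-paired cation) | CC(C)=CCC/C(C)=C/CC/C(C)=C/CC/C(C)=C/C=C1\C(=O)C(C)=CC(O)=C1C | intermediate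
6 | (2R)-2,5,8-trimethyl-2-[(3E,7E)-4,8,12-trimethyltrideca-3,7,11-trien-1-yl]-2H-chromen-6-ol | CC(C)=CCC/C(C)=C/CC/C(C)=C/CC[C@]1(C)C=Cc2c(C)c(O)cc(C)c2O1 | intermediate
7 | (2R)-2,5,8-trimethyl-2-[(3E,7E)-4,8,12-trimethyltrideca-3,7,11-trien-1-yl]-3,4-dihydro-2H-chromen-6-ol (β-tocotrienol, CID5282348) | CC(C)=CCC/C(C)=C/CC/C(C)=C/CC[C@]1(C)CCc2c(C)c(O)cc(C)c2O1 | target

Total step count: 3
Longest linear sequence: 3 steps (1 → 2 → 6 → 7)

Steps most likely to fail

Risk 1 (step 2): the chiral anion may discriminate poorly between the methyl group and the homofarnesyl chain at the closing terminus, or the neutral oxatriene may leave the catalyst pocket and close without control. Carbon–carbon bond formation may also be too slow at the temperature that the selective closure needs, and the activated enal may be intercepted by its own 6,7-alkene (carbonyl-ene or Prins closure) before the arene adds. The fallback sets out from 2 and 3 and uses known chemistry. The racemic chromenylation (PhB(OH)2, 1 equiv, cat. AcOH, toluene, reflux with azeotropic removal of water) should give racemic 2,5,8-trimethyl-2-[(3E,7E)-4,8,12-trimethyltrideca-3,7,11-trien-1-yl]-2H-chromen-6-ol F1. Preparative chromatography on a cellulose tris(3,5-dimethylphenylcarbamate) chiral stationary phase would then separate F1 into 6 and the (2S)-chromene F2, which is set aside. The fallback comes back to the route at 6.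

Risk 2 (step 3): the ring alkene lies between the quaternary C2 and the arene carbon next to the 5-methyl group, so its coordination to rhodium may be slow enough for side-chain saturation or alkene migration to compete. The fallback sets out from 6 and changes the basis of selectivity from sterics to conjugation. Sodium in boiling ethanol is a dissolving-metal electron-transfer reduction that should act only on the aryl-conjugated C3=C4 bond and leave isolated alkenes alone. It comes back to the route directly at 7 and makes no new compound (F0).

Risk 3 (step 1): partial 2E to 2Z isomerisation on the oxidant surface, or incomplete conversion, would feed a geometrically mixed enal into the key step and erode its selectivity. The fallback sets out from 1 and replaces surface oxidation by substitution and N-oxide oxidation. PBr3 in Et2O at −10 °C should give (2E,6E,10E)-1-bromo-3,7,11,15-tetramethylhexadeca-2,6,10,14-tetraene (geranylgeranyl bromide) F3. Treatment of F3 with 4-methylmorpholine N-oxide in MeCN at 0 °C to rt (Kornblum-type oxidation of an allylic halide) should give the enal without touching the 2,3-double bond. It comes back to the route at 2.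

Further compounds
F1 | step 2 | racemic 2,5,8-trimethyl-2-[(3E,7E)-4,8,12-trimethyltrideca-3,7,11-trien-1-yl]-2H-chromen-6-ol | CC(C)=CCC/C(C)=C/CC/C(C)=C/CCC1(C)C=Cc2c(C)c(O)cc(C)c2O1
F2 | step 2 | (2S)-2,5,8-trimethyl-2-[(3E,7E)-4,8,12-trimethyltrideca-3,7,11-trien-1-yl]-2H-chromen-6-ol | CC(C)=CCC/C(C)=C/CC/C(C)=C/CC[C@@]1(C)C=Cc2c(C)c(O)cc(C)c2O1
F3 | step 1 | (2E,6E,10E)-1-bromo-3,7,11,15-tetramethylhexadeca-2,6,10,14-tetraene (geranylgeranyl bromide) | CC(C)=CCC/C(C)=C/CC/C(C)=C/CC/C(C)=C/CBr
F0 | step 3 | none | none
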